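The numbers in the tables come from a simulation with constants of no real substance; the scatter is artificial.

Early in the alpha run E is still going in, up to 50 s, so I read the clearing of E from the end of the feed onward. I have to decide whether the flask with 50 µM of L, left for 20 min, is worth charging as it stands.

- alpha: E 0.050 M (fed, over 50 s); L 100 µM; run made earlier
- flask: E 0.050 M (fed, over 50 s); L 50 µM; time 20 min

alpha run (percent of the E charged)

| time / s | E / % | J / % |
|---|---|---|
| 10.0 | 21 | 1 |
| 20.0 | 38 | 5 |
| 30.0 | 49 | 7 |
| 50.0 | 81 | 20 |
| 80.0 | 67 | 33 |
| 90.0 | 60 | 40 |
| 120 | 48 | 53 |

(standard deviation of a reading: 2 percentage points)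

- at 20 min, what has stopped the reaction, if anything has (all of E has reacted / it is still moving / forward and back rates have come level / no working catalyst is left)
- part of the E gone at 20 min
- the J standing at 20 min, as a percentage of the E charged

- the numbers in the tables scatter by 2 percentage points (one standard deviation)
- percentages count the whole charge, also what has not yet gone in
- the reaction counts as stopped when no species that holds the E changes by six tenths of a point or more over the second half of the time
- no earlier run changes the charge of L; that part of a forecast is a guess

In the flask the large part, E gone, will look after itself, so I reckon just the small remainder of E as a fraction of the charge. My clearing constant is the share of the standing E that goes per second at the alpha charge of L (a pseudo-first-order constant), read from alpha's E at 50.0 s and 120 s: 0.00747 s⁻¹. I scale it by the charge of L, which is a guess, since no earlier run changes L. I start the clock at 25.0 s, when E has on average entered.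

constant in the flask: 0.00747 s⁻¹ × 50 µM / 100 µM = 0.00374 s⁻¹

E left at 10.0 min: exp(−0.00374 s⁻¹ × 575 s) = 11.7 %

E left at 20 min: exp(−0.00374 s⁻¹ × 1180 s) = 1.24 %

On my reckoning the fall of 10 percentage points between those two times means the stopping rule still counts the flask as moving. So I charge 50 µM of L and leave it the full 20 min.

The forecast, “Guessing first order in L” with its own constant, says it is still moving, with 99 % of E gone (88 % to 100 %) and 99 % of J (85 % to 100 %).

    E + L → Q (k = 280 L mol⁻¹ s⁻¹)
    Q → L + J (k = 4.50 s⁻¹)
    L ⇌ Z (K = 17.0, k = 0.00710 s⁻¹)

The flask gives 90.0 % of E gone and 90.0 % of J, both 9 points below the forecast, and at 20 min the state is: it is still moving. At 20.0 min Z, a form of the catalyst L outside its working round, holds 92.1 % of the catalyst charged in the flask. Read through the clearing constant scaled to this flask, the 10 % of E left in the flask is a working time of 10.3 min, less than the 19.6 min I reckoned. With that working time and 0.00747 s⁻¹ scaled to 8.5 × 10⁻⁵ M of L, a neighbour flask should keep 2.01 % of its E at 20.0 min, and that neighbour stands at 1.73 %.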